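Set [G] against [E] before anything else, for these flasks and these questions.

| setting | cedar | oak | dusk | winter |
|---|---|---|---|---|
| E | 0.14 M | 0.27 M | 0.20 M | 0.10 M |
| X | 0.01 mol% | 0.01 mol% | 0.01 mol% | 0.01 mol% |
| remark | run made earlier | run made earlier |  |  |
| time |  |  | 4.0 min | 15 min |

| run | time / min | G / % | E / % |
|---|---|---|---|
| cedar | 0.500 | 39 | 18 |
| cedar | 1.33 | 47 | 4 |
| cedar | 2.50 | 41 | 2 |
| cedar | 4.00 | 35 | 4 |
| oak | 0.500 | 40 | 8 |
| oak | 1.33 | 38 | 7 |
| oak | 2.50 | 35 | 2 |
| oak | 4.00 | 30 | 3 |

(readings scatter by 1.5 percentage points)

- where the amount of E changes, what is given in equivalents or mol% on it follows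

* which one finishes higher in amount of G, in percent of the E charged ("neither" within 2 percentage points) (dusk / winter / neither)
* amount of G at the end, in percent of the E charged, dusk
* amount of G at the end, in percent of the E charged, winter

From 1.33 min on, E stays at or below 7% in cedar and oak while G declines. So I add up G and E over those readings of both runs and divide. Time drops out, and I get the pooled ratio, summed [G] over summed [E], 10.3, a reading that carries the scatter of 1.5 percentage points on small E. Single readings of E this small can neither show nor exclude a steady ratio, so I assume one, as in a pre-equilibrium: I take E to follow G down, and a loss running through E then scales with G.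

Dusk brackets directly: at 4.00 min the same loading gave 35% at 0.14 M and 30% at 0.27 M, and 0.20 M lies between, so I interpolate to 32.7%.

Winter runs for 15 min. The same line, extended to 0.10 M, puts it at 36.5% at 4.00 min. For my floor, suppose each loss takes one E: G then falls exponentially at cedar's 0.110 /min, down to 10.8%. For my ceiling, suppose each loss takes two partners: 1/[G] then grows linearly, at a pace proportional to the charge, which gives 20.5%. I commit to their geometric mean, 14.9%, and to dusk, whose lower end stands higher than winter's ceiling.

The forecast says dusk, with 33% and 11%, the latter “uncertain because it lies well beyond the observed time window”; both stand inside my brackets.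

The flask gives dusk, with 31.6% and 17.2%, inside both brackets.

    D ⇌ X + G (K = 0.220 M, k = 230 /s)
    E + G → J (k = 0.0570 /M/s)
    E + X ⇌ D (K = 39.0 /M, k = 35000 /M/s)
    E → Q (k = 0.0100 /s)
    2 E → Z (k = 0.0910 /M/s)

My mean for winter stands 2.3 points low. Winter ends with 45.4% of the E charged as Q. Dusk left until 10 min holds G at 18.0%; dividing that by my 10.3 gives E at 1.75%, and that flask holds E at 1.92%.

The data come from a simulation from invented constants, noise included.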